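(Readings and results come from a simulation for an exercise.)

- One run at one loading of solid partner cannot show what more solid does to the rates, so I reckon from what the beta run can show and carry that to the new flasks.

| flask | substrate | reagent | solid partner | remark | time |
|---|---|---|---|---|---|
| beta | 0.020 M | 2.2 equiv | 1 equiv | run made earlier |  |
| Saturday's | 0.020 M | 1.50 equiv | 1.00 equiv |  | 3.0 min |
| Thursday's | 0.020 M | 1.50 equiv | 2.00 equiv |  | 3.0 min |
| Wednesday's | 0.020 M | 1.50 equiv | 4.00 equiv |  | 3.0 min |

beta run (percent of the substrate charged)

| time / s | open intermediate / % | substrate / % | homo product / % | target / % |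
|---|---|---|---|---|
| 10.0 | 48.1 | 20.6 | 30.8 | 0.2 |
| 20.0 | 35.0 | 6.0 | 59.3 | 2.0 |
| 40.0 | 16.7 | 0.6 | 78.3 | 4.0 |
| 60.0 | 8.7 | 0 | 84.7 | 6.5 |
| 80.0 | 6.2 | 0 | 85.4 | 8.2 |
| 120 | 1.2 | 0.2 | 87.1 | 10.6 |

(readings scatter by 0.5 percentage points)

- percent here means substrate units held: one homo product counts as two
- solid partner is a solid; its amount is given per volume of the solution
- the earlier runs were read with a standard deviation of 0.5 percentage points
- steps under discussion: substrate + reagent -> open intermediate; reagent + fresh partner -> second intermediate; open intermediate + second intermediate -> target; 2 open intermediate -> homo product; solid partner <-> fresh partner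
- at the start none of the solid partner is in solution

- which of these there is most of at the end, counted by the substrate in it, Saturday's (substrate / target / open intermediate / homo product)
- which of these there is most of at the end, counted by the substrate in it, Thursday's (substrate / target / open intermediate / homo product)
- which of these there is most of at the end, counted by the substrate in it, Wednesday's (substrate / target / open intermediate / homo product)
- final amount of the leader among these, as a percentage of the substrate charged, in Saturday's
- final amount of the leader among these, as a percentage of the substrate charged, in Thursday's
- final amount of the leader among these, as a percentage of the substrate charged, in Wednesday's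

- I take rates as fractions of the substrate charged per minute. In the beta run, homo product starts at 1.85 min⁻¹ over the first 10.0 s.
- Between 20.0 s and 60.0 s its rate reads 0.381 min⁻¹, slower by a factor of 4.86. From 60.0 s to 120 s it reads 0.0240 min⁻¹, slower by a further factor of 15.9. Within this slowing, substrate reads 0.6% at 40.0 s.
- Over the same two windows target goes from 0.0675 min⁻¹ to 0.0410 min⁻¹, a factor of 1.65. Late in the run it therefore outruns homo product, but homo product already reads 84.7% at 60.0 s.
- Dividing one accumulated rate by the other removes time. At the last reading, target over target plus homo product is 10.8%; I call this the target share φ, a selectivity in share form.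
- The beta run gives me no factor for the solid, so I carry φ unchanged to Saturday's, Thursday's and Wednesday's. I assume that the change of reagent from 2.2 equiv to 1.50 equiv leaves φ as it is, and I take target and homo product as the two places where the substrate ends. On these assumptions my own reckoning puts homo product in the lead in each, at about 89.2%.
- The forecast also names homo product, homo product and homo product, but at 86%, 81% and 70%, so its figure falls from Saturday's to Wednesday's where mine stays level. Its grounds are these: “I assume dissolution flux scales with solid loading”.
- The flasks give homo product at 86.6%, 86.6% and 86.6%, with target at 11.2%, 11.2% and 11.2%. The target share on Saturday's is 11.5%, and on Wednesday's 11.5%, beside φ of 10.8%.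

    substrate + reagent → open intermediate (k = 4.80 M⁻¹ s⁻¹)
    reagent + fresh partner → second intermediate (k = 2.40 M⁻¹ s⁻¹)
    open intermediate + second intermediate → target (k = 2.30 M⁻¹ s⁻¹)
    2 open intermediate → homo product (k = 4.10 M⁻¹ s⁻¹)
    solid partner ⇌ fresh partner, rate k5*(cs5 - [fresh partner]) while solid is left; crystals form when [fresh partner] > cs5 (solubility = 7.10 mM, k = 0.0320 s⁻¹)

- A neighbour of Saturday's, charged with 0.900 equiv of reagent, ends with 0.083% of its reagent and 20.6% of the substrate left, and homo product at 71.3%. Its target stands at 4.61%, so its target share is 6.07%, less than φ of 10.8%.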